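**Plan**

1. Retrosynthesis cuts, in order: the phenol O–Si bond, the C5–propenyl bond (bromine stands in for the alkene), the C2–C3 bond of the dihydrofuran ring, and the aryl O–CH2 ether bond. This leads back to 2'-hydroxy-3'-methoxyacetophenone and syringaldehyde.
2. Forward: the two arenes are joined as an aryl benzyl ether and the acetyl group is turned into a diazo group. A rhodium carbene at the future C3 then inserts into the ether C–H at the future C2 and closes the dihydrofuran ring (O1–C2–C3–C3a–C7a).
3. Enabling feature: C2 carries a hydrogen that is α to O1 and benzylic to the electron-rich syringyl ring, and it lies 1,5 to C3 across the C3a–C7a edge of the benzene ring. The acetyl methyl becomes the C3 methyl with no redox adjustment.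
4. Stereochemistry: the chiral dirhodium carboxylate sets C3 (R) in the insertion, which should give the cis ring (2S,3R). Reversible acid ionization of the C2–O1 bond then corrects C2 to R (trans) under control of C3.
5. End game: Suzuki–Miyaura coupling with an E-propenylboronate (retention of alkene geometry), then fluoride desilylation.

Key step: step 6

The enantiomer of Rh2(PTAD)4 is chosen so that it delivers the 3R carbene face.

**Step 1**
Reactants: 1 2'-hydroxy-3'-methoxyacetophenone
Product: 2 1-(5-bromo-2-hydroxy-3-methoxyphenyl)ethan-1-one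
Conditions: NBS, MeCN, 0 °C to rt
Reagents that add atoms: N-bromosuccinimide, O=C1CCC(=O)N1Br
Why: Electrophilic aromatic bromination; the only open position that is para to the phenol OH and meta to the acetyl group is C5, so one regioisomer should form.

**Step 2**
Reactants: 3 syringaldehyde (4-hydroxy-3,5-dimethoxybenzaldehyde)
Product: 4 3,5-dimethoxy-4-(triisopropylsilyloxy)benzaldehyde
Conditions: TIPSCl, imidazole, DMF, rt
Reagents that add atoms: triisopropylsilyl chloride, CC(C)[Si](Cl)(C(C)C)C(C)C
Why: Imidazole-promoted silyl ether formation; the hindered TIPS aryl ether is chosen to survive hydrazine, the carbene step, acid and aqueous base, and to leave with fluoride at the end.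

**Step 3**
Reactants: 4 3,5-dimethoxy-4-(triisopropylsilyloxy)benzaldehyde
Product: 5 [3,5-dimethoxy-4-(triisopropylsilyloxy)phenyl]methanol
Conditions: NaBH4, MeOH, 0 °C
Reagents that add atoms: none
Why: Borohydride reduction of the aldehyde to the primary benzylic alcohol, to which the aryl silyl ether is inert at 0 °C.

**Step 4**
Reactants: 2 1-(5-bromo-2-hydroxy-3-methoxyphenyl)ethan-1-one; 5 [3,5-dimethoxy-4-(triisopropylsilyloxy)phenyl]methanol
Product: 6 1-[5-bromo-2-{[3,5-dimethoxy-4-(triisopropylsilyloxy)benzyl]oxy}-3-methoxyphenyl]ethan-1-one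
Conditions: PPh3, DIAD, THF, 0 °C to rt
Reagents that add atoms: none
Why: Mitsunobu etherification; the acidic ortho-acylphenol is alkylated at oxygen by the activated primary benzylic alcohol under neutral conditions, which spares the silyl ether and avoids an unstable para-silyloxybenzyl halide.

**Step 5**
Reactants: 6 1-[5-bromo-2-{[3,5-dimethoxy-4-(triisopropylsilyloxy)benzyl]oxy}-3-methoxyphenyl]ethan-1-one
Product: 7 hydrazone of ketone 6 (N-unsubstituted; C=N geometry not defined)
Conditions: N2H4·H2O (excess), AcOH (cat.), EtOH, 70 °C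
Reagents that add atoms: hydrazine (used as the monohydrate), NN
Why: Hydrazone formation by condensation; excess hydrazine suppresses azine formation, and the C=N geometry does not matter because both isomers give the same diazoalkane.

**Step 6**
Reactants: 7 hydrazone of ketone 6
Product: 9 (2S,3R)-5-bromo-2-[3,5-dimethoxy-4-(triisopropylsilyloxy)phenyl]-7-methoxy-3-methyl-2,3-dihydrobenzofuran (2,3-cis), via diazoalkane 8 (not isolated)
Conditions: MnO2, CH2Cl2, 0 °C, filtration through Celite; then slow addition of the cold filtrate to Rh2(PTAD)4 (dirhodium tetrakis[(1-adamantyl)(N-phthalimido)acetate], 1 mol %, the antipode that furnishes (2S,3R)-9), CH2Cl2, −20 °C to 0 °C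
Reagents that add atoms: none
Why: MnO2 dehydrogenates the hydrazone to the aryl(methyl)diazomethane 8, which loses N2 on the dirhodium tetracarboxylate to give a donor/donor rhodium carbene at the future C3; this carbene inserts into one of the two enantiotopic C–H bonds of the OCH2 group through a three-centre, hydride-transfer-like transition state with retention at carbon. The closest known reaction type is the enantioselective intramolecular 1,5-C–H insertion of ortho-(benzyloxy)aryl diazo compounds to 2,3-dihydrobenzofurans under chiral dirhodium carboxylate catalysis. The five-membered ring O1–C2–C3–C3a–C7a is closed by 1,5-insertion, with the carbene carbon and the C–H carbon as the ring termini, which is the only ring size the ortho tether allows without strain. C3 is set by the carbene face that the chiral phthalimido-carboxylate ligands leave open, and C2 by which enantiotopic hydrogen is engaged in the compact transition state that puts the syringyl group and the carbene methyl on the same side, so the cis (2S,3R) product should form under catalyst control. The step needs insertion to outrun the 1,2-hydride shift of the methyl-bearing carbene (to a styrene), azine formation and intermolecular reactions; the doubly activated C–H held next to the carbene, the low electrophilicity of the donor/donor carbene, the bulky carboxylate ligands, the low temperature and the slow addition of dilute 8 should secure this.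

**Step 7**
Reactants: 9 (2S,3R)-cis-dihydrobenzofuran
Product: 10 (2R,3R)-5-bromo-2-[3,5-dimethoxy-4-(triisopropylsilyloxy)phenyl]-7-methoxy-3-methyl-2,3-dihydrobenzofuran (2,3-trans)
Conditions: CF3CO2H, CH2Cl2, 0 °C; NaHCO3 quench
Reagents that add atoms: none
Why: Acid-mediated epimerization by reversible SN1 ring opening; ionization of the C2–O1 bond gives the para-silyloxybenzyl cation (a protonated para-quinone methide), and its reclosure by the phenol should funnel the material to the more stable 2,3-trans isomer while C3 is untouched.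

**Step 8**
Reactants: 10 (2R,3R)-trans-bromide; 11 (E)-prop-1-enylboronic acid pinacol ester
Product: 12 (2R,3R)-2-[3,5-dimethoxy-4-(triisopropylsilyloxy)phenyl]-7-methoxy-3-methyl-5-[(E)-prop-1-enyl]-2,3-dihydrobenzofuran
Conditions: Pd(dppf)Cl2 (5 mol %), K3PO4, 1,4-dioxane/H2O, 80 °C
Reagents that add atoms: none
Why: Suzuki–Miyaura cross-coupling of the aryl bromide with the alkenylboronate, which transfers the propenyl group with retention of the E geometry and does not touch the two ring stereocentres.

**Step 9**
Reactants: 12 (2R,3R)-silyl ether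
Product: 13 4-[(2R,3R)-7-methoxy-3-methyl-5-[(E)-prop-1-enyl]-2,3-dihydrobenzofuran-2-yl]-2,6-dimethoxyphenol
Conditions: Bu4NF, AcOH, THF, 0 °C
Reagents that add atoms: none
Why: Fluoride-mediated desilylation of the aryl silyl ether; the acetic acid buffer keeps the liberated phenoxide from opening the ring through a para-quinone methide, so the alkene and both stereocentres should be unaffected.

**Compound list**

1 | 2'-hydroxy-3'-methoxyacetophenone | CC(=O)c1cccc(OC)c1O | starting material
2 | 1-(5-bromo-2-hydroxy-3-methoxyphenyl)ethan-1-one | CC(=O)c1cc(Br)cc(OC)c1O | intermediate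
3 | syringaldehyde | COc1cc(C=O)cc(OC)c1O | starting material
4 | 3,5-dimethoxy-4-(triisopropylsilyloxy)benzaldehyde | COc1cc(C=O)cc(OC)c1O[Si](C(C)C)(C(C)C)C(C)C | intermediate
5 | [3,5-dimethoxy-4-(triisopropylsilyloxy)phenyl]methanol | COc1cc(CO)cc(OC)c1O[Si](C(C)C)(C(C)C)C(C)C | intermediate
6 | 1-[5-bromo-2-{[3,5-dimethoxy-4-(triisopropylsilyloxy)benzyl]oxy}-3-methoxyphenyl]ethan-1-one | CC(=O)c1cc(Br)cc(OC)c1OCc1cc(OC)c(O[Si](C(C)C)(C(C)C)C(C)C)c(OC)c1 | intermediate
7 | hydrazone of ketone 6 | CC(=NN)c1cc(Br)cc(OC)c1OCc1cc(OC)c(O[Si](C(C)C)(C(C)C)C(C)C)c(OC)c1 | intermediate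
8 | 5-bromo-1-(1-diazoethyl)-2-{[3,5-dimethoxy-4-(triisopropylsilyloxy)benzyl]oxy}-3-methoxybenzene | CC(=[N+]=[N-])c1cc(Br)cc(OC)c1OCc1cc(OC)c(O[Si](C(C)C)(C(C)C)C(C)C)c(OC)c1 | intermediate
9 | (2S,3R)-5-bromo-2-[3,5-dimethoxy-4-(triisopropylsilyloxy)phenyl]-7-methoxy-3-methyl-2,3-dihydrobenzofuran (cis) | Brc1cc(OC)c2c(c1)[C@@H](C)[C@@H](c1cc(OC)c(O[Si](C(C)C)(C(C)C)C(C)C)c(OC)c1)O2 | intermediate
10 | (2R,3R)-5-bromo-2-[3,5-dimethoxy-4-(triisopropylsilyloxy)phenyl]-7-methoxy-3-methyl-2,3-dihydrobenzofuran (trans) | Brc1cc(OC)c2c(c1)[C@@H](C)[C@H](c1cc(OC)c(O[Si](C(C)C)(C(C)C)C(C)C)c(OC)c1)O2 | intermediate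
11 | (E)-prop-1-enylboronic acid pinacol ester | C/C=C/B1OC(C)(C)C(C)(C)O1 | starting material
12 | (2R,3R)-2-[3,5-dimethoxy-4-(triisopropylsilyloxy)phenyl]-7-methoxy-3-methyl-5-[(E)-prop-1-enyl]-2,3-dihydrobenzofuran | C/C=C/c1cc(OC)c2c(c1)[C@@H](C)[C@H](c1cc(OC)c(O[Si](C(C)C)(C(C)C)C(C)C)c(OC)c1)O2 | intermediate
13 | 4-[(2R,3R)-7-methoxy-3-methyl-5-[(E)-prop-1-enyl]-2,3-dihydrobenzofuran-2-yl]-2,6-dimethoxyphenol | C/C=C/c1cc(OC)c2c(c1)[C@@H](C)[C@H](c1cc(OC)c(O)c(OC)c1)O2 | target

**Step count and risks**

Total step count: 9. Longest linear sequence: 8 steps (steps 2 to 9, from syringaldehyde 3).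

Steps most likely to fail:

Step 6. The methyl-bearing carbene may undergo 1,2-hydride shift to a styrene faster than it inserts, the diazoalkane may couple to the azine, or the catalyst may give insufficient facial control. The fallback uses a carbene with no β-hydrogen and sets out from ketone 6. Oxidation of the acetyl group with SeO2 in pyridine should give the arylglyoxylic acid F1, and trimethylsilyldiazomethane in toluene/MeOH its methyl ester F2. Condensation with p-toluenesulfonohydrazide gives the tosylhydrazone F3, and Bamford–Stevens elimination with DBU in CH2Cl2 the methyl aryldiazoacetate F4. Intramolecular C–H insertion of this donor/acceptor carbene with Rh2(S-PTTL)4 (dirhodium tetrakis[N-phthaloyl-(S)-tert-leucinate], or its enantiomer, whichever sets C2 as R) in toluene at −60 °C should give the cis ester F5 (2R,3S). NaOMe in MeOH epimerizes the acidic C3 to the trans ester F6 (2R,3R). DIBAL-H reduces it to the primary alcohol F7, TsCl in pyridine gives the tosylate F8, and LiEt3BH in THF replaces the tosylate by hydride. This gives the trans-bromide 10, where the route is rejoined at step 8; steps 5 to 7 are not needed.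

Step 7. The silyloxy-substituted ring may ionize only under acid strong enough to remove the silyl group or to let the open cation lose the C3 proton and re-add it, which would erode the C3 configuration; equilibration may also stop short. The fallback reverses the order of deprotection and epimerization and sets out from cis compound 9. Bu4NF/AcOH in THF gives the cis phenol, (2S,3R)-4-(5-bromo-7-methoxy-3-methyl-2,3-dihydrobenzofuran-2-yl)-2,6-dimethoxyphenol F9. The free para-hydroxybenzyl aryl ether should open reversibly to the neutral para-quinone methide with only a catalytic amount of camphor-10-sulfonic acid in CH2Cl2 at 0 °C to rt, and reclosure should give the trans phenol, the (2R,3R) isomer F10. Suzuki–Miyaura coupling of this unprotected phenol with boronate 11 under the conditions of step 8 then gives the target 13 directly.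

Step 5. The N-unsubstituted hydrazone of an aryl methyl ketone may disproportionate to the azine on concentration, and hot hydrazine may attack the aryl silyl ether. The fallback changes the carbene precursor and sets out from ketone 6. Condensation with 2-(trifluoromethyl)benzenesulfonohydrazide in MeOH at rt should give the stable N-sulfonylhydrazone F11. Deprotonation with NaH in CH2Cl2 and warming from −40 °C in the presence of the dirhodium catalyst releases diazoalkane 8 by Bamford–Stevens elimination without any oxidant. The diazoalkane is consumed in the same flask to give 9, where the route continues with step 7.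

**Further compounds**

F1 | step 6 | 2-[5-bromo-2-{[3,5-dimethoxy-4-(triisopropylsilyloxy)benzyl]oxy}-3-methoxyphenyl]-2-oxoacetic acid | OC(=O)C(=O)c1cc(Br)cc(OC)c1OCc1cc(OC)c(O[Si](C(C)C)(C(C)C)C(C)C)c(OC)c1
F2 | step 6 | methyl ester of F1 | COC(=O)C(=O)c1cc(Br)cc(OC)c1OCc1cc(OC)c(O[Si](C(C)C)(C(C)C)C(C)C)c(OC)c1
F3 | step 6 | tosylhydrazone of F2 | COC(=O)C(=NNS(=O)(=O)c1ccc(C)cc1)c1cc(Br)cc(OC)c1OCc1cc(OC)c(O[Si](C(C)C)(C(C)C)C(C)C)c(OC)c1
F4 | step 6 | methyl 2-[5-bromo-2-{[3,5-dimethoxy-4-(triisopropylsilyloxy)benzyl]oxy}-3-methoxyphenyl]-2-diazoacetate | COC(=O)C(=[N+]=[N-])c1cc(Br)cc(OC)c1OCc1cc(OC)c(O[Si](C(C)C)(C(C)C)C(C)C)c(OC)c1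
F5 | step 6 | methyl (2R,3S)-5-bromo-2-[3,5-dimethoxy-4-(triisopropylsilyloxy)phenyl]-7-methoxy-2,3-dihydrobenzofuran-3-carboxylate (cis) | Brc1cc(OC)c2c(c1)[C@H](C(=O)OC)[C@H](c1cc(OC)c(O[Si](C(C)C)(C(C)C)C(C)C)c(OC)c1)O2
F6 | step 6 | methyl (2R,3R)-5-bromo-2-[3,5-dimethoxy-4-(triisopropylsilyloxy)phenyl]-7-methoxy-2,3-dihydrobenzofuran-3-carboxylate (trans) | Brc1cc(OC)c2c(c1)[C@@H](C(=O)OC)[C@H](c1cc(OC)c(O[Si](C(C)C)(C(C)C)C(C)C)c(OC)c1)O2
F7 | step 6 | [(2R,3S)-5-bromo-2-[3,5-dimethoxy-4-(triisopropylsilyloxy)phenyl]-7-methoxy-2,3-dihydrobenzofuran-3-yl]methanol (trans) | Brc1cc(OC)c2c(c1)[C@@H](CO)[C@H](c1cc(OC)c(O[Si](C(C)C)(C(C)C)C(C)C)c(OC)c1)O2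
F8 | step 6 | p-toluenesulfonate of F7 (trans, 2R,3S) | Brc1cc(OC)c2c(c1)[C@@H](COS(=O)(=O)c1ccc(C)cc1)[C@H](c1cc(OC)c(O[Si](C(C)C)(C(C)C)C(C)C)c(OC)c1)O2
F9 | step 7 | (2S,3R)-4-(5-bromo-7-methoxy-3-methyl-2,3-dihydrobenzofuran-2-yl)-2,6-dimethoxyphenol (cis) | Brc1cc(OC)c2c(c1)[C@@H](C)[C@@H](c1cc(OC)c(O)c(OC)c1)O2
F10 | step 7 | (2R,3R)-4-(5-bromo-7-methoxy-3-methyl-2,3-dihydrobenzofuran-2-yl)-2,6-dimethoxyphenol (trans) | Brc1cc(OC)c2c(c1)[C@@H](C)[C@H](c1cc(OC)c(O)c(OC)c1)O2
F11 | step 5 | N-[2-(trifluoromethyl)benzenesulfonyl]hydrazone of ketone 6 | CC(=NNS(=O)(=O)c1ccccc1C(F)(F)F)c1cc(Br)cc(OC)c1OCc1cc(OC)c(O[Si](C(C)C)(C(C)C)C(C)C)c(OC)c1
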